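## Structural features

The target 16 is a flavanone: benzene ring A (C4a, C5, C6, C7, C8, C8a) is fused along C4a–C8a to the dihydropyranone ring C (O1, C2, C3, C4, C4a, C8a), and C2 carries a 2,3,4-trimethoxyphenyl ring B. Ring A is a phloroglucinol nucleus, with oxygen on C5 and C7 (methyl ethers) and on C8a (O1), all mutually meta, and with the C4 acyl carbon on C4a. Read as a chain, C2–C3–C4–C4a–C8a–C8–C7–C6–C5 bears oxygen on every second carbon (C2, C4, C8a, C7, C5); the core is thus a folded poly-β-carbonyl chain in which O1 bridges C2 and C8a and one C–C bond, C4a–C5, closes ring A, and this is the feature the key step exploits. The only stereocentre is C2 (S); it is benzylic, ether-bound to O1 and β to the C4 ketone, with no neighbouring centre to relay from. It is fragile in both directions: base removes H3 and expels O1 as a phenoxide (E1cB, retro-oxa-Michael) to an achiral 2'-hydroxychalcone, and strong acid can ionize C2–O1 because the 2'- and 4'-methoxy groups of ring B stabilize the benzylic cation. A free 5-hydroxyl would be chelated to the C4 carbonyl and slow to alkylate. The real difficulty is therefore to obtain the O1–C2 bond in one configuration and give it no chance to reopen, which routes that close ring C last through that bond cannot guarantee. The route in one sentence: ring A is made last, by thermal Claisen-type folding of a masked β-carbonyl chain that hangs from C8a of an enantiopure 2-aryl-2,3-dihydropyran-4-one already containing O1–C2.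

## Logic of the disconnections

16 ⇒ 15. The two O–CH3 bonds on O5 and O7 are cut. Both oxygens are carbonyl oxygens of the folded chain and emerge as hydroxyls when ring A aromatizes, so 15 is the direct product of folding. The gain is that no pre-made, differentiated phenol is needed for ring A. The forward step must alkylate the chelated 5-OH without a base able to remove H3.

15 ⇒ 12 (key). The C4a–C5 bond is cut and ring A is de-aromatized, through 14 back to 13, where C5 is a ketene carbon and C7 a ketone, and then to 12, where both are hidden in one acetonide heterocycle. This removes the benzene ring, its three oxygen positions and the acyl–aryl junction at once and leaves monocyclic ring C with a four-carbon appendage on C8a. The cut is placed at C4a–C5 because, with O1 already tied to C8a, C4a is the only nucleophilic carbon that can reach C5 through a six-membered array, so aldol and lactone folds are closed by construction. The forward step must generate 13 without acid or base, so that C2 is untouched, and must close faster than 13 is intercepted.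

12 ⇒ 10 (through 11). The enol-ether bond O1–C8a is cut, not O1–C2. That bond forms by addition of the C2 hydroxyl to the C8a carbonyl and loss of water, so the C2–O bond is never broken and the configuration of C2 is carried, not made, at ring closure. The gain is an open chain in which every oxygenated carbon is a carbonyl or a silyl ether. The forward step needs acid mild enough not to ionize the benzylic carbon, and the hydroxyl must choose the C8a carbonyl (six-membered) over the others.

10 ⇒ 6 + 9. The C4–C4a bond is cut in the Claisen sense: C4 as acyl donor, C4a as the terminal carbon of a dianion. This makes the route convergent, one half holding C2 and ring B and an achiral half holding all ring A carbons. The forward step needs acylation at the terminal carbon only and no β-elimination of the C2 silyloxy group.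

9 ⇒ 7 + 8. The C8–C8a bond is cut, again in the Claisen sense, to two purchased compounds: 8 supplies C4a and C8a, and 7 supplies C8, C7, C6 and C5 with C7 and C5 already masked. The forward step needs reaction at the γ-carbon of the dienolate of 7.

6 ⇒ 5 ⇒ 4. The silyl group is removed and then the C2–H bond is cut, tracing the stereocentre to a prochiral aryl ketone. The gain is that the only stereocentre comes from a catalyst-controlled reduction of a ketone with two very different substituents. The demand is high face selection on an ortho-substituted, electron-rich aryl ketone.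

4 ⇒ 1 + 2. The C2–C3 bond is cut to 1 (C2 and ring B) and 2 (C3 and C4). The whole skeleton is then a benzoate starter and four acetate-level units (2, 8 and the two halves of 7) joined head to tail, the chain of the biosynthesis cut one carbon earlier.

## Other disconnections considered

Alternative 1: Cut O1–C2. The forward key step is the intramolecular oxa-Michael addition of the 2'-hydroxyl of chalcone A1 (one aldol condensation from purchased parts) under a chiral base or hydrogen-bond catalyst, giving 16 directly. This is the first route that comes to mind and the shortest on paper. The chosen plan is preferred on mechanistic grounds: the ring closure is the microscopic reverse of the racemization pathway of 16, so any catalyst basic enough to close A1 can also reopen the product. A 6'-methoxy chalcone also has an uncatalysed background closure. Good selectivity in this reaction class usually depends on an extra activating group at C3 that must be installed and removed, which cancels the step advantage.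

Alternative 2: Cut C2–C1' (the bond to ring B). The forward key step is an enantioselective 1,4-addition of boronic acid A3 to chromone A2, for example with Pd(OCOCF3)2 and a chiral pyridine–oxazoline ligand or with a rhodium–chiral diene catalyst. It is a fair route, but it is the second textbook answer. The coupling partners also sit at a poor corner of the scope: A3 is ortho-substituted and electron-rich, so protodeboronation should compete with a slowed migratory insertion. The 5-methoxy group of A2 lowers the electrophilicity of the enone and crowds the carbonyl, so face selection is less assured than a ketone reduction.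

Alternative 3: Cut C2–C3. The forward key step is an enantioselective intramolecular carbenoid C–H insertion of diazoketone A4 into its benzylic O–CH2 group with a chiral dirhodium carboxylate such as Rh2(PTTL)4 (enantiomer chosen for the C2 configuration of 16). The ether oxygen lies five atoms from the carbene carbon, so a five-membered oxonium ylide and a subsequent [1,2]-benzyl shift (ring contraction) should compete with the six-membered insertion. The electron-rich ring B also invites Buchner-type attack, and face control for a terminal diazoketone in a 1,6-insertion is not dependable. The chosen plan sets C2 by a more predictable reaction.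

Key step: step 7

Assumption: atom labels (O1, C2 … C8a) are those of the target and are used for the corresponding atoms of every intermediate; 1,3-dicarbonyl compounds are drawn as keto forms; lithium enolates made from numbered compounds are treated as their deprotonated forms and carry no numbers of their own.

## Steps

Step 1
Reactants: 1 2,3,4-trimethoxybenzoic acid; 2 N-methoxy-N-methylacetamide
Product: 4 N-methoxy-N-methyl-3-oxo-3-(2,3,4-trimethoxyphenyl)propanamide, via acyl imidazolide 3 (not isolated)
Conditions: CDI, THF, rt; then Li enolate of 2 (LDA, THF, −78 °C), −78 to 0 °C; aq. NH4Cl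
Reagents that add atoms: none
Why: Crossed Claisen condensation: the amide enolate is C-acylated by the acyl imidazolide, and a second equivalent of enolate takes up the acidic β-keto amide so that it is not acylated again.

Step 2
Reactants: 4 N-methoxy-N-methyl-3-oxo-3-(2,3,4-trimethoxyphenyl)propanamide
Product: 5 (S)-3-hydroxy-N-methoxy-N-methyl-3-(2,3,4-trimethoxyphenyl)propanamide
Conditions: RuCl[(S,S)-TsDPEN](p-cymene) (1 mol %), HCO2H/Et3N 5:2, CH2Cl2, 30 °C
Reagents that add atoms: none
Why: Noyori–Ikariya asymmetric transfer hydrogenation of an aryl ketone; the aryl group is placed by its CH/π contact with the arene ligand, so the (S,S)-ligand should deliver the (S)-carbinol in the same sense as for acetophenone (the amide arm takes the place of methyl and the order O > aryl > CH2 is unchanged), which sets C2.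

Step 3
Reactants: 5 (S)-3-hydroxy-N-methoxy-N-methyl-3-(2,3,4-trimethoxyphenyl)propanamide
Product: 6 (S)-3-(tert-butyldimethylsilyloxy)-N-methoxy-N-methyl-3-(2,3,4-trimethoxyphenyl)propanamide
Conditions: TBSCl, imidazole, DMF, rt
Reagents that add atoms: tert-butyldimethylsilyl chloride, CC(C)(C)[Si](C)(C)Cl
Why: Standard silylation of a secondary alcohol; it removes the acidic OH before the dianion chemistry and does not touch C2.

Step 4
Reactants: 7 2,2,6-trimethyl-4H-1,3-dioxin-4-one; 8 acetyl chloride
Product: 9 2,2-dimethyl-6-(2-oxopropyl)-4H-1,3-dioxin-4-one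
Conditions: LiHMDS (2.1 equiv), THF, −78 °C; then 8, −78 °C; aq. NH4Cl
Reagents that add atoms: none
Why: Vinylogous Claisen acylation: γ-deprotonation of 7 gives the lithium dienolate, which is C-acylated at its γ-carbon; the excess dienolate absorbs the more acidic product.

Step 5
Reactants: 9 2,2-dimethyl-6-(2-oxopropyl)-4H-1,3-dioxin-4-one; 6 (S)-3-(tert-butyldimethylsilyloxy)-N-methoxy-N-methyl-3-(2,3,4-trimethoxyphenyl)propanamide
Product: 10 6-[(6S)-6-(tert-butyldimethylsilyloxy)-2,4-dioxo-6-(2,3,4-trimethoxyphenyl)hexyl]-2,2-dimethyl-4H-1,3-dioxin-4-one
Conditions: 9, LDA (2.2 equiv), THF, −78 °C; then 6, −78 to −20 °C; aq. NH4Cl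
Reagents that add atoms: none
Why: Claisen-type acylation of a 1,3-dicarbonyl dianion at its last-formed, most nucleophilic terminal carbon (C4a); the N-methoxy-N-methyl amide holds the tetrahedral adduct as a lithium chelate until work-up, so one acyl transfer occurs, and C2 is not involved.

Step 6
Reactants: 10 6-[(6S)-6-(tert-butyldimethylsilyloxy)-2,4-dioxo-6-(2,3,4-trimethoxyphenyl)hexyl]-2,2-dimethyl-4H-1,3-dioxin-4-one
Product: 12 2,2-dimethyl-6-{[(2S)-4-oxo-2-(2,3,4-trimethoxyphenyl)-3,4-dihydro-2H-pyran-6-yl]methyl}-4H-1,3-dioxin-4-one, via free hydroxy diketone 11 (not isolated)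
Conditions: aq. HF (48%), MeCN, 0 °C to rt; then PPTS (cat.), 4 Å MS, CH2Cl2, rt
Reagents that add atoms: none
Why: Desilylation followed by cyclodehydration of a δ-hydroxy-1,3-diketone: the C2 hydroxyl adds to the C8a carbonyl (six-membered hemiketal) and water is lost towards C4a to give the conjugated vinylogous ester; the C2–O bond is never broken, so the (S) configuration is retained, and the weak acids chosen should not ionize the benzylic carbon.

Step 7
Reactants: 12 2,2-dimethyl-6-{[(2S)-4-oxo-2-(2,3,4-trimethoxyphenyl)-3,4-dihydro-2H-pyran-6-yl]methyl}-4H-1,3-dioxin-4-one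
Product: 15 (S)-5,7-dihydroxy-2-(2,3,4-trimethoxyphenyl)chroman-4-one, via acylketene 13 (not isolated), via dienone 14 (not isolated)
Conditions: PhMe (0.005 M), 110 °C, slow addition of 12, N2
Reagents that add atoms: none
Why: Proposed new method: heating should expel acetone from the dioxinone by retro-[4+2] to give acylketene 13, whose C7 ketone enolizes towards C8 so that ketene, enol and the C8a=C4a enol ether of ring C form a (Z)-dienylketene; six-electron electrocyclization (in polar terms, C-acylation of the enol-ether carbon C4a by the ketene carbon C5) forms C4a–C5 and gives dienone 14, which tautomerizes irreversibly to phenol 15. The closest known reaction types are the thermolysis of keto-dioxinones to acylketenes used in biomimetic resorcylate synthesis and the dienylketene-to-phenol electrocyclization of the Danheiser benzannulation; what has not been shown is a 2,3-dihydro-4H-pyran-4-one as the terminus. Ring A closes as a six-membered carbocycle by thermal disrotatory 6π-electrocyclization, formally a 6-exo attack on the ketene carbonyl carbon. No stereocentre is made; C2 is a spectator and the neutral, aprotic, base-free medium offers no path for E1cB opening of ring C. The step needs Claisen-type folding (C4a to C5) over aldol folding, lactone formation and intermolecular ketene capture. The substrate secures this because O1 is already a dialkyl enol-ether oxygen, so the O-acylation to a 2-pyranone open to a free triketo chain is impossible. The only carbonyl an aldol could use, C4, is a deactivated vinylogous ester, and C4a is the only nucleophilic carbon within reach of a six-membered transition state. High dilution suppresses ketene dimerization and acylation of the product phenols.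

Step 8
Reactants: 15 (S)-5,7-dihydroxy-2-(2,3,4-trimethoxyphenyl)chroman-4-one
Product: 16 (S)-5,7-dimethoxy-2-(2,3,4-trimethoxyphenyl)chroman-4-one
Conditions: MeI (excess), Ag2O, CH2Cl2, rt, dark
Reagents that add atoms: iodomethane, CI
Why: Purdie methylation: Ag2O activates MeI and takes up HI without a soluble strong base, so the free 7-OH and the chelated 5-OH should both be O-methylated while H3 is not removed, and C2 should keep its configuration.

## Compound list

1 | 2,3,4-trimethoxybenzoic acid | OC(=O)c1ccc(OC)c(OC)c1OC | starting material
2 | N-methoxy-N-methylacetamide | CC(=O)N(C)OC | starting material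
3 | 1-(2,3,4-trimethoxybenzoyl)-1H-imidazole | O=C(c1ccc(OC)c(OC)c1OC)n1ccnc1 | intermediate
4 | N-methoxy-N-methyl-3-oxo-3-(2,3,4-trimethoxyphenyl)propanamide | CON(C)C(=O)CC(=O)c1ccc(OC)c(OC)c1OC | intermediate
5 | (S)-3-hydroxy-N-methoxy-N-methyl-3-(2,3,4-trimethoxyphenyl)propanamide | O[C@H](c1ccc(OC)c(OC)c1OC)CC(=O)N(C)OC | intermediate
6 | (S)-3-(tert-butyldimethylsilyloxy)-N-methoxy-N-methyl-3-(2,3,4-trimethoxyphenyl)propanamide | CC(C)(C)[Si](C)(C)O[C@H](c1ccc(OC)c(OC)c1OC)CC(=O)N(C)OC | intermediate
7 | 2,2,6-trimethyl-4H-1,3-dioxin-4-one | CC1=CC(=O)OC(C)(C)O1 | starting material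
8 | acetyl chloride | CC(=O)Cl | starting material
9 | 2,2-dimethyl-6-(2-oxopropyl)-4H-1,3-dioxin-4-one | CC(=O)CC1=CC(=O)OC(C)(C)O1 | intermediate
10 | 6-[(6S)-6-(tert-butyldimethylsilyloxy)-2,4-dioxo-6-(2,3,4-trimethoxyphenyl)hexyl]-2,2-dimethyl-4H-1,3-dioxin-4-one | CC(C)(C)[Si](C)(C)O[C@H](c1ccc(OC)c(OC)c1OC)CC(=O)CC(=O)CC1=CC(=O)OC(C)(C)O1 | intermediate
11 | 6-[(6S)-6-hydroxy-2,4-dioxo-6-(2,3,4-trimethoxyphenyl)hexyl]-2,2-dimethyl-4H-1,3-dioxin-4-one | O[C@H](c1ccc(OC)c(OC)c1OC)CC(=O)CC(=O)CC1=CC(=O)OC(C)(C)O1 | intermediate
12 | 2,2-dimethyl-6-{[(2S)-4-oxo-2-(2,3,4-trimethoxyphenyl)-3,4-dihydro-2H-pyran-6-yl]methyl}-4H-1,3-dioxin-4-one | O=C1C=C(CC2=CC(=O)OC(C)(C)O2)O[C@H](c2ccc(OC)c(OC)c2OC)C1 | intermediate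
13 | 4-[(2S)-4-oxo-2-(2,3,4-trimethoxyphenyl)-3,4-dihydro-2H-pyran-6-yl]but-1-ene-1,3-dione | O=C=CC(=O)CC1=CC(=O)C[C@@H](c2ccc(OC)c(OC)c2OC)O1 | intermediate
14 | (2S)-7-hydroxy-2-(2,3,4-trimethoxyphenyl)-2,3-dihydro-4H-chromene-4,5(4aH)-dione (C4a transient, unassigned) | O=C1C=C(O)C=C2O[C@H](c3ccc(OC)c(OC)c3OC)CC(=O)C12 | intermediate
15 | (S)-5,7-dihydroxy-2-(2,3,4-trimethoxyphenyl)chroman-4-one | Oc1cc(O)c2c(c1)O[C@H](c1ccc(OC)c(OC)c1OC)CC2=O | intermediate
16 | (S)-5,7-dimethoxy-2-(2,3,4-trimethoxyphenyl)chroman-4-one | COc1cc(OC)c2c(c1)O[C@H](c1ccc(OC)c(OC)c1OC)CC2=O | target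

## Step count and least certain steps

Total: 8 steps. Longest linear sequence: 7 steps (1, 2, 3, 5, 6, 7, 8); step 4 is a one-step branch.

Step 7 (key step, proposed new method). The ketene may be consumed between molecules (dimerization, acylation of product phenols, capture by traces of water followed by decarboxylation) faster than it closes. The reason is that the enol-ether carbon C4a is deactivated by the C4 carbonyl and the reactive (Z)-enol geometry may be sparsely populated. Fallback with known chemistry, setting out from 12 and returning at 15: 12 is heated in toluene containing methanol, which traps the acylketene as methyl 3-oxo-4-[(2S)-4-oxo-2-(2,3,4-trimethoxyphenyl)-3,4-dihydro-2H-pyran-6-yl]butanoate F1. F1 is then closed by a Dieckmann-type Claisen condensation with Mg(OMe)2 in MeOH at rt: deprotonation at C8 gives a dienolate that attacks the ester through C4a, and loss of methanol and aromatization give 15. Contact with base is kept short and the quench is cold and acidic, because the phenolate of 15 can open ring C.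

Step 8. Alkylation of the chelated 5-OH may be slow, and forcing it may remove H3, open ring C and erode the configuration of C2, or lead to C-methylation of ring A. Fallback, setting out from 15 and returning at 16: the C4 carbonyl, which causes both the chelation and the E1cB pathway, is taken out of play for the methylation. NaBH4 in MeOH at 0 °C gives (2S)-2-(2,3,4-trimethoxyphenyl)-3,4-dihydro-2H-chromene-4,5,7-triol F2 (C4 epimers, both usable). MeI and K2CO3 in acetone at rt then methylate the two now ordinary phenols to (2S)-5,7-dimethoxy-2-(2,3,4-trimethoxyphenyl)chroman-4-ol F3, kept away from acid. Dess–Martin periodinane with NaHCO3 in CH2Cl2 restores the ketone and gives 16.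

Step 5. The dianion may act as a base towards H3 of 6, after which β-elimination of the silyloxy group destroys the acyl donor and C2, in place of acyl transfer. Fallback, setting out from 6 and returning at 10: DIBAL-H in CH2Cl2 at −78 °C reduces 6 to (S)-3-(tert-butyldimethylsilyloxy)-3-(2,3,4-trimethoxyphenyl)propanal F4. An aldehyde adds the dianion of 9 faster than it is deprotonated, giving the aldol 6-[(6S)-6-(tert-butyldimethylsilyloxy)-4-hydroxy-2-oxo-6-(2,3,4-trimethoxyphenyl)hexyl]-2,2-dimethyl-4H-1,3-dioxin-4-one F5 (C4 epimers). Dess–Martin oxidation of the new carbinol gives 10.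

Step 6. The diketo-dioxinone may fold in the aldol sense (attack of the dioxinone ring carbon C6 on the C4 carbonyl and aromatization) before the hemiketal forms and dehydrates. The benzylic carbinol may also ionize or eliminate under the acid. Fallback, setting out from 6 and returning at 13 within step 7: ring C is closed on a shorter chain that cannot aromatize, and the ketene precursor is added afterwards. The dianion of allyl acetoacetate (LDA, THF, −78 °C) is acylated by 6 to allyl (7S)-7-(tert-butyldimethylsilyloxy)-3,5-dioxo-7-(2,3,4-trimethoxyphenyl)heptanoate F6. Aqueous HF in MeCN gives allyl 2-[(2S)-4-oxo-2-(2,3,4-trimethoxyphenyl)-3,4-dihydro-2H-pyran-6-yl]acetate F7. Pd(PPh3)4 and morpholine remove the allyl group under neutral conditions to give 2-[(2S)-4-oxo-2-(2,3,4-trimethoxyphenyl)-3,4-dihydro-2H-pyran-6-yl]acetic acid F8, which is used at once. Meldrum's acid, EDC and DMAP give 5-{1-hydroxy-2-[(2S)-4-oxo-2-(2,3,4-trimethoxyphenyl)-3,4-dihydro-2H-pyran-6-yl]ethylidene}-2,2-dimethyl-1,3-dioxane-4,6-dione F9. Heating F9 in toluene releases acylketene 13, which continues to 15 as in step 7.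

## Further compounds

F1 | step 7 | methyl 3-oxo-4-[(2S)-4-oxo-2-(2,3,4-trimethoxyphenyl)-3,4-dihydro-2H-pyran-6-yl]butanoate | COC(=O)CC(=O)CC1=CC(=O)C[C@@H](c2ccc(OC)c(OC)c2OC)O1
F2 | step 8 | (2S)-2-(2,3,4-trimethoxyphenyl)-3,4-dihydro-2H-chromene-4,5,7-triol (C4 epimers) | Oc1cc(O)c2c(c1)O[C@H](c1ccc(OC)c(OC)c1OC)CC2O
F3 | step 8 | (2S)-5,7-dimethoxy-2-(2,3,4-trimethoxyphenyl)chroman-4-ol (C4 epimers) | COc1cc(OC)c2c(c1)O[C@H](c1ccc(OC)c(OC)c1OC)CC2O
F4 | step 5 | (S)-3-(tert-butyldimethylsilyloxy)-3-(2,3,4-trimethoxyphenyl)propanal | CC(C)(C)[Si](C)(C)O[C@H](c1ccc(OC)c(OC)c1OC)CC=O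
F5 | step 5 | 6-[(6S)-6-(tert-butyldimethylsilyloxy)-4-hydroxy-2-oxo-6-(2,3,4-trimethoxyphenyl)hexyl]-2,2-dimethyl-4H-1,3-dioxin-4-one (C4 epimers) | CC(C)(C)[Si](C)(C)O[C@H](c1ccc(OC)c(OC)c1OC)CC(O)CC(=O)CC1=CC(=O)OC(C)(C)O1
F6 | step 6 | allyl (7S)-7-(tert-butyldimethylsilyloxy)-3,5-dioxo-7-(2,3,4-trimethoxyphenyl)heptanoate | C=CCOC(=O)CC(=O)CC(=O)C[C@@H](c1ccc(OC)c(OC)c1OC)O[Si](C)(C)C(C)(C)C
F7 | step 6 | allyl 2-[(2S)-4-oxo-2-(2,3,4-trimethoxyphenyl)-3,4-dihydro-2H-pyran-6-yl]acetate | C=CCOC(=O)CC1=CC(=O)C[C@@H](c2ccc(OC)c(OC)c2OC)O1
F8 | step 6 | 2-[(2S)-4-oxo-2-(2,3,4-trimethoxyphenyl)-3,4-dihydro-2H-pyran-6-yl]acetic acid | OC(=O)CC1=CC(=O)C[C@@H](c2ccc(OC)c(OC)c2OC)O1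
F9 | step 6 | 5-{1-hydroxy-2-[(2S)-4-oxo-2-(2,3,4-trimethoxyphenyl)-3,4-dihydro-2H-pyran-6-yl]ethylidene}-2,2-dimethyl-1,3-dioxane-4,6-dione | CC1(C)OC(=O)C(=C(O)CC2=CC(=O)C[C@@H](c3ccc(OC)c(OC)c3OC)O2)C(=O)O1
A1 | alternative 1 | (E)-1-(2-hydroxy-4,6-dimethoxyphenyl)-3-(2,3,4-trimethoxyphenyl)prop-2-en-1-one | COc1cc(O)c(C(=O)/C=C/c2ccc(OC)c(OC)c2OC)c(OC)c1
A2 | alternative 2 | 5,7-dimethoxy-4H-chromen-4-one | COc1cc(OC)c2c(c1)OC=CC2=O
A3 | alternative 2 | (2,3,4-trimethoxyphenyl)boronic acid | COc1ccc(B(O)O)c(OC)c1OC
A4 | alternative 3 | 2-diazo-1-{2,4-dimethoxy-6-[(2,3,4-trimethoxybenzyl)oxy]phenyl}ethan-1-one | COc1cc(OC)c(C(=O)C=[N+]=[N-])c(OCc2ccc(OC)c(OC)c2OC)c1
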